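**Retrosynthetic overview**

1. The target is opened to an acyclic enol-ether β-diketone. One acid treatment unmasks the acetyl group, closes the pyran ring first (C1–OH onto C3=O) and the carbocycle last (aldol condensation C5→C4a).
2. That chain is cut at C4–C4a (crossed Claisen) and at C6–C7 into three pieces joined in one flask: a malate-derived α-hydroxy methyl ketone, a two-carbon acetyl anion unit, and the side-chain enone.
3. Key bond C6–C7: 1-ethoxyvinyllithium (acetyl anion equivalent) adds to the chelated C7 ketone and sets the C7 tertiary carbinol. The same two carbons later serve as the C5 enol nucleophile that closes the carbocycle.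
4. The ketone comes from dimethyl (R)-malate (C8) by Fráter–Seebach hydroxymethylation (C8a, C1).
5. The side-chain enone comes from methacrolein by (Z)-crotylboration (C4', C5'), hydroxyl-directed epoxidation (C3'), ylide homologation and cross-metathesis.

Assumption: the SMILES is taken literally, i.e. (7S,8R,8aS) in the core, (3R,4S,5R) in the side chain and an E alkene; isochromene numbering (C1–C8a) and primed side-chain numbering (C1'–C7') are used throughout.

**Route**

Step 1
Reactants: 1 methacrolein; 2 cis-but-2-ene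
Product: 6 (3S,4R)-2,4-dimethylhexa-1,5-dien-3-ol, via (Z)-but-2-enylpotassium 3 (not isolated), via (Z)-crotyldiisopinocampheylborane 4 (not isolated), via diisopinocampheylborinate ester 5 (not isolated)
Conditions: 2, KOtBu, nBuLi, THF, –78 → –45 °C; (–)-Ipc2BOMe, –78 °C; BF3·OEt2; 1, –78 °C; then NaOH, H2O2, 0 °C → rt
Reagents that add atoms: none
Why: Brown asymmetric crotylboration through a closed chair transition state, in which the Z-crotyl geometry gives the syn OH/Me pair and the Ipc ligands derived from (+)-α-pinene direct attack on the Si face of the aldehyde, setting C4' (S) and C5' (R).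

Step 2
Reactants: 6 (3S,4R)-2,4-dimethylhexa-1,5-dien-3-ol
Product: 7 (1S,2R)-2-methyl-1-[(2R)-2-methyloxiran-2-yl]but-3-en-1-ol
Conditions: tBuOOH (1.2 equiv, decane), VO(acac)2 (3 mol %), CH2Cl2, 0 °C → rt
Reagents that add atoms: tert-butyl hydroperoxide, CC(C)(C)OO
Why: Hydroxyl-directed vanadium-catalysed epoxidation reacts only at the allylic 1,1-disubstituted alkene, and A(1,2) strain between the 2-methyl group and the carbinol substituent in the vanadate transition state gives the erythro epoxy alcohol, which is the anti C3'–O/C4'–OH relationship needed (C3' R).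

Step 3
Reactants: 7 (1S,2R)-2-methyl-1-[(2R)-2-methyloxiran-2-yl]but-3-en-1-ol
Product: 8 (1S,2R)-2-methyl-1-[(2R)-2-methyloxiran-2-yl]butan-1-ol
Conditions: H2 (1 atm), RhCl(PPh3)3 (3 mol %), benzene/EtOH 1:1, rt
Reagents that add atoms: none
Why: Homogeneous hydrogenation saturates the only remaining alkene, the unhindered vinyl group, to the ethyl group and leaves the epoxide and all stereocentres untouched.

Step 4
Reactants: 8 (1S,2R)-2-methyl-1-[(2R)-2-methyloxiran-2-yl]butan-1-ol
Product: 9 (3R,4S,5R)-3,5-dimethylhept-1-ene-3,4-diol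
Conditions: Me3S+ I– (4 equiv), nBuLi (3.8 equiv), THF, –10 °C → rt
Reagents that add atoms: trimethylsulfonium iodide, C[S+](C)C.[I-]
Why: Excess dimethylsulfonium methylide (Corey–Chaykovsky reagent) opens the epoxide at its CH2 carbon and the resulting β-oxido sulfonium salt is deprotonated and loses Me2S (one-carbon epoxide-to-allylic-alcohol homologation), so the quaternary C3' centre is never touched and a Payne shift is blocked because it would need substitution at that quaternary carbon.

Step 5
Reactants: 9 (3R,4S,5R)-3,5-dimethylhept-1-ene-3,4-diol; 10 methyl vinyl ketone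
Product: 11 (3E,5R,6S,7R)-5,6-dihydroxy-5,7-dimethylnon-3-en-2-one
Conditions: 10 (5 equiv), second-generation Hoveyda–Grubbs catalyst RuCl2(H2IMes)(=CH-C6H4-2-OiPr) (5 mol %), CH2Cl2, 40 °C
Reagents that add atoms: none
Why: Olefin cross-metathesis between a non-dimerising quaternary allylic alcohol and an electron-poor enone is selective for the cross product and gives the E enone under thermodynamic control.

Step 6
Reactants: 12 dimethyl (R)-malate
Product: 14 methyl (3S,4R)-4-hydroxy-5-oxooxolane-3-carboxylate, via hydroxymethyl diester 13 (not isolated)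
Conditions: LiN(iPr)2 (2.2 equiv), THF, –78 → –20 °C; CH2O (g, from cracked paraformaldehyde), –78 °C; then TsOH·H2O (5 mol %), CH2Cl2, rt
Reagents that add atoms: formaldehyde, C=O
Why: Fráter–Seebach reaction in which the chelated dilithium alkoxide–enolate is attacked by formaldehyde anti to the C8 oxygen, giving the anti (2R,3S) product (C8a S), and the new primary hydroxyl lactonises onto the α-hydroxy ester so the two carboxyl groups become differentiated.

Step 7
Reactants: 14 methyl (3S,4R)-4-hydroxy-5-oxooxolane-3-carboxylate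
Product: 16 methyl (2S,3R)-3-hydroxy-2-(hydroxymethyl)-4-oxopentanoate, via Weinreb amide 15 (not isolated)
Conditions: MeNH(OMe)·HCl (1.15 equiv), iPrMgCl (3.3 equiv), THF, –20 °C; then MeMgBr (1.5 equiv), –40 → –20 °C
Reagents that add atoms: methylmagnesium bromide, C[Mg]Br
Why: The α-hydroxy γ-lactone is much more electrophilic than the methyl ester, so the magnesium amide opens it to the Weinreb amide, whose chelated tetrahedral adduct with MeMgBr collapses to the methyl ketone only on work-up (one-pot Weinreb ketone synthesis), with no stereocentre touched; 16 equilibrates with its cyclic hemiketal.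

Step 8
Reactants: 16 methyl (2S,3R)-3-hydroxy-2-(hydroxymethyl)-4-oxopentanoate; 17 ethyl vinyl ether; 11 (3E,5R,6S,7R)-5,6-dihydroxy-5,7-dimethylnon-3-en-2-one
Product: 21 (3S,4R,5S,9E,11R,12S,13R)-2-ethoxy-3,4,11,12-tetrahydroxy-5-(hydroxymethyl)-3,11,13-trimethylpentadeca-1,9-diene-6,8-dione, via 1-ethoxyvinyllithium 18 (not isolated), via ethoxyvinyl carbinol ester 19 (not isolated), via enol ether lactone 20 (not isolated)
Conditions: 17, tBuLi, THF, –78 → 0 °C (gives 18); 16, LiN(SiMe3)2 (2.0 equiv), THF, –78 °C, then 18 (1.2 equiv), –78 → 0 °C; then 11 premixed with LiN(SiMe3)2 (4.2 equiv), THF, –78 → –20 °C; pH 7 buffer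
Reagents that add atoms: none
Why: 1-Ethoxyvinyllithium acts as an acetyl anion (acyl anion umpolung) and adds to the C7 ketone, held in a five-membered lithium chelate with the C8 alkoxide, from the face opposite C8a (Cram chelate model), which joins two carbonyl-type carbons and sets the C7 tertiary carbinol (S); the tertiary alkoxide then lactonises onto the ester and the γ-lactone acylates the kinetic methyl enolate of 11 (crossed Claisen condensation), the flanking alkoxides suppressing enolisation of the lactone.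

Step 9
Reactants: 21 (3S,4R,5S,9E,11R,12S,13R)-2-ethoxy-3,4,11,12-tetrahydroxy-5-(hydroxymethyl)-3,11,13-trimethylpentadeca-1,9-diene-6,8-dione
Product: 24 (7S,8R,8aS)-3-[(1E,3R,4S,5R)-3,4-dihydroxy-3,5-dimethylhept-1-en-1-yl]-7,8-dihydroxy-7-methyl-1,7,8,8a-tetrahydro-6H-isochromen-6-one, via acetyl triketone 22 (not isolated), via dihydropyranone 23 (not isolated)
Conditions: TsOH·H2O (0.5 equiv), THF/H2O 10:1, 0 → 45 °C
Reagents that add atoms: water, O
Why: Aqueous acid hydrolyses the enol ether to the acetyl group, the primary C1–OH adds to the C3 carbonyl of the β-diketone and dehydrates to the 2,3-dihydro-4H-pyran-4-one, and the methyl ketone enol then adds to the protonated C4a carbonyl and dehydrates (Robinson-type intramolecular aldol condensation) to the fully conjugated dienone, the only irreversible outcome among the possible hemiketal equilibria; no new stereocentre is formed.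

**Compound list**

1 | methacrolein (2-methylprop-2-enal) | CC(=C)C=O | starting material
2 | cis-but-2-ene | C/C=C\C | starting material
3 | (Z)-but-2-enylpotassium | C/C=C\C[K] | intermediate
4 | (Z)-crotyldiisopinocampheylborane (Ipc groups from (+)-α-pinene) | C/C=C\CB([C@@H]1C[C@@H]2C[C@@H](C2(C)C)[C@H]1C)[C@@H]1C[C@@H]2C[C@@H](C2(C)C)[C@H]1C | intermediate
5 | (3S,4R)-2,4-dimethylhexa-1,5-dien-3-yl diisopinocampheylborinate | C=C(C)[C@@H](OB([C@@H]1C[C@@H]2C[C@@H](C2(C)C)[C@H]1C)[C@@H]1C[C@@H]2C[C@@H](C2(C)C)[C@H]1C)[C@H](C)C=C | intermediate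
6 | (3S,4R)-2,4-dimethylhexa-1,5-dien-3-ol | C=C(C)[C@@H](O)[C@H](C)C=C | intermediate
7 | (1S,2R)-2-methyl-1-[(2R)-2-methyloxiran-2-yl]but-3-en-1-ol | C1O[C@@]1(C)[C@@H](O)[C@H](C)C=C | intermediate
8 | (1S,2R)-2-methyl-1-[(2R)-2-methyloxiran-2-yl]butan-1-ol | C1O[C@@]1(C)[C@@H](O)[C@H](C)CC | intermediate
9 | (3R,4S,5R)-3,5-dimethylhept-1-ene-3,4-diol | C=C[C@@](C)(O)[C@@H](O)[C@H](C)CC | intermediate
10 | methyl vinyl ketone (but-3-en-2-one) | CC(=O)C=C | starting material
11 | (3E,5R,6S,7R)-5,6-dihydroxy-5,7-dimethylnon-3-en-2-one | CC(=O)/C=C/[C@@](C)(O)[C@@H](O)[C@H](C)CC | intermediate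
12 | dimethyl (R)-malate | COC(=O)[C@H](O)CC(=O)OC | starting material
13 | dimethyl (2R,3S)-2-hydroxy-3-(hydroxymethyl)butanedioate | COC(=O)[C@H](O)[C@@H](C(=O)OC)CO | intermediate
14 | methyl (3S,4R)-4-hydroxy-5-oxooxolane-3-carboxylate | O=C1[C@H](O)[C@@H](C(=O)OC)CO1 | intermediate
15 | methyl (2S,3R)-3-hydroxy-2-(hydroxymethyl)-4-[methoxy(methyl)amino]-4-oxobutanoate | CON(C)C(=O)[C@H](O)[C@@H](C(=O)OC)CO | intermediate
16 | methyl (2S,3R)-3-hydroxy-2-(hydroxymethyl)-4-oxopentanoate | CC(=O)[C@H](O)[C@@H](C(=O)OC)CO | intermediate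
17 | ethyl vinyl ether | CCOC=C | starting material
18 | 1-ethoxyvinyllithium | CCOC(=C)[Li] | intermediate
19 | methyl (2S,3R,4S)-5-ethoxy-3,4-dihydroxy-2-(hydroxymethyl)-4-methylhex-5-enoate | CCOC(=C)[C@@](C)(O)[C@H](O)[C@@H](C(=O)OC)CO | intermediate
20 | (3S,4R,5S)-5-(1-ethoxyethenyl)-4-hydroxy-3-(hydroxymethyl)-5-methyloxolan-2-one | CCOC(=C)[C@]1(C)[C@H](O)[C@H](CO)C(=O)O1 | intermediate
21 | (3S,4R,5S,9E,11R,12S,13R)-2-ethoxy-3,4,11,12-tetrahydroxy-5-(hydroxymethyl)-3,11,13-trimethylpentadeca-1,9-diene-6,8-dione | CCOC(=C)[C@@](C)(O)[C@H](O)[C@@H](C(=O)CC(=O)/C=C/[C@@](C)(O)[C@@H](O)[C@H](C)CC)CO | intermediate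
22 | (3S,4R,5S,9E,11R,12S,13R)-3,4,11,12-tetrahydroxy-5-(hydroxymethyl)-3,11,13-trimethylpentadec-9-ene-2,6,8-trione | CC(=O)[C@@](C)(O)[C@H](O)[C@@H](C(=O)CC(=O)/C=C/[C@@](C)(O)[C@@H](O)[C@H](C)CC)CO | intermediate
23 | (3S)-3-[(1R,2S)-1,2-dihydroxy-2-methyl-3-oxobutyl]-6-[(1E,3R,4S,5R)-3,4-dihydroxy-3,5-dimethylhept-1-en-1-yl]-2,3-dihydro-4H-pyran-4-one | CC(=O)[C@@](C)(O)[C@H](O)[C@@H]1COC(/C=C/[C@@](C)(O)[C@@H](O)[C@H](C)CC)=CC1=O | intermediate
24 | (7S,8R,8aS)-3-[(1E,3R,4S,5R)-3,4-dihydroxy-3,5-dimethylhept-1-en-1-yl]-7,8-dihydroxy-7-methyl-1,7,8,8a-tetrahydro-6H-isochromen-6-one | CC[C@@H](C)[C@H](O)[C@](C)(O)/C=C/C1=CC2=CC(=O)[C@@](C)(O)[C@H](O)[C@@H]2CO1 | target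

**Step count and risks**

Total steps: 9. Longest linear sequence: 7 (steps 1–5, then 8 and 9); steps 6–7 form the second branch.

Most likely to fail, first: step 8. Three polyanionic events run in one flask, so the vinyllithium may over-add, chelate control by lithium alone may be modest, or the Claisen may stall. The fallback sets out from 16 and comes back to the route at 22. The acetyl anion is delivered instead as an acetylide and unmasked only at the end. Ethynylmagnesium bromide (HC≡CMgBr, 4 equiv, THF, –78 → 0 °C) adds under magnesium chelate control with the same facial sense to give methyl (2S,3R,4R)-3,4-dihydroxy-2-(hydroxymethyl)-4-methylhex-5-ynoate F4. On warming this lactonises to (3S,4R,5R)-5-ethynyl-4-hydroxy-3-(hydroxymethyl)-5-methyloxolan-2-one F5, which is stable and can be purified. In a separate flask F5 is acylated by the lithium enolate of 11 to give (3R,4R,5S,9E,11R,12S,13R)-3,4,11,12-tetrahydroxy-5-(hydroxymethyl)-3,11,13-trimethylpentadec-9-en-1-yne-6,8-dione F6. Gold-catalysed Markovnikov hydration of the terminal propargylic alcohol (Ph3PAuNTf2, wet 1,4-dioxane, rt) then gives 22, which continues under the step 9 conditions.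

Second: step 9. The acid-catalysed aldol onto a vinylogous ester carbonyl is the least precedented event; competing hemiketals (C8–OH or C7–OH onto the diketone), C8a epimerisation or ionisation of the tertiary allylic C3'–OH could divert material. The fallback sets out from 21 and comes back at 24. The cascade is split and the carbocycle is closed under basic instead of acidic activation. Pyridinium p-toluenesulfonate in wet acetone at 0 °C stops at the dihydropyranone 23, which is isolated. Excess LiN(SiMe3)2 (THF, –78 → –20 °C) then forms the kinetic methyl ketone enolate, which adds to the pyranone carbonyl (C5–C4a) to give the aldol (7S,8R,8aS)-3-[(1E,3R,4S,5R)-3,4-dihydroxy-3,5-dimethylhept-1-en-1-yl]-4a,7,8-trihydroxy-7-methyl-1,4a,5,7,8,8a-hexahydro-6H-isochromen-6-one F7. Brief exposure to AcOH eliminates the C4a hydroxyl (Stork–Danheiser-type transposition) to give 24.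

Third: step 7. The lactone-over-ester selectivity of the amidation, and the formaldehyde aldol of step 6 that feeds it, are argued by analogy. The fallback sets out from 12 and comes back at 16, avoiding the lactone altogether. Fráter–Seebach alkylation of 12 with benzyl chloromethyl ether (LiN(iPr)2, THF, –78 → –10 °C) gives dimethyl (2R,3S)-3-[(benzyloxy)methyl]-2-hydroxybutanedioate F1. Amidation selective for the α-hydroxy ester (MeNH(OMe)·HCl, AlMe3, CH2Cl2, 0 °C) gives methyl (2S,3R)-2-[(benzyloxy)methyl]-3-hydroxy-4-[methoxy(methyl)amino]-4-oxobutanoate F2. MeMgBr (THF, –40 °C) gives methyl (2S,3R)-2-[(benzyloxy)methyl]-3-hydroxy-4-oxopentanoate F3, and hydrogenolysis (H2, Pd/C, EtOAc) returns 16.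

**Further compounds**

F1 | step 7 | dimethyl (2R,3S)-3-[(benzyloxy)methyl]-2-hydroxybutanedioate | COC(=O)[C@H](O)[C@@H](C(=O)OC)COCc1ccccc1
F2 | step 7 | methyl (2S,3R)-2-[(benzyloxy)methyl]-3-hydroxy-4-[methoxy(methyl)amino]-4-oxobutanoate | CON(C)C(=O)[C@H](O)[C@@H](C(=O)OC)COCc1ccccc1
F3 | step 7 | methyl (2S,3R)-2-[(benzyloxy)methyl]-3-hydroxy-4-oxopentanoate | CC(=O)[C@H](O)[C@@H](C(=O)OC)COCc1ccccc1
F4 | step 8 | methyl (2S,3R,4R)-3,4-dihydroxy-2-(hydroxymethyl)-4-methylhex-5-ynoate | C#C[C@@](C)(O)[C@H](O)[C@@H](C(=O)OC)CO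
F5 | step 8 | (3S,4R,5R)-5-ethynyl-4-hydroxy-3-(hydroxymethyl)-5-methyloxolan-2-one | C#C[C@]1(C)[C@H](O)[C@H](CO)C(=O)O1
F6 | step 8 | (3R,4R,5S,9E,11R,12S,13R)-3,4,11,12-tetrahydroxy-5-(hydroxymethyl)-3,11,13-trimethylpentadec-9-en-1-yne-6,8-dione | C#C[C@@](C)(O)[C@H](O)[C@@H](C(=O)CC(=O)/C=C/[C@@](C)(O)[C@@H](O)[C@H](C)CC)CO
F7 | step 9 | (7S,8R,8aS)-3-[(1E,3R,4S,5R)-3,4-dihydroxy-3,5-dimethylhept-1-en-1-yl]-4a,7,8-trihydroxy-7-methyl-1,4a,5,7,8,8a-hexahydro-6H-isochromen-6-one (4a-epimers) | CC[C@@H](C)[C@H](O)[C@](C)(O)/C=C/C1=CC2(O)CC(=O)[C@@](C)(O)[C@H](O)[C@@H]2CO1
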